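**Retrosynthetic overview**

1. The C18–O ester is cut last (Steglich esterification) into labdane alcohol 26 and hydroxy acid 39. Both halves come from one enone (3) through one silyl enol ether (10), made by a catalytic asymmetric conjugate addition of a butenyl Grignard reagent and O-silylation of the magnesium enolate.
2. Ring A of 26 is removed as an ethyl vinyl ketone equivalent (7, C1–C4 plus C19): C1–C10 by Michael addition and C4–C5 by aldol condensation in the same flask. The feature that allows this: ring A carries nothing on C1–C3 and shares only the C5–C10 bond with ring B, and the methyl-bearing quaternary C10 lies between C5 and the side-chain carbon C9. So C5 can be a ketone, C10 its enolate carbon (stored regiospecifically in 10 and released with MeLi), and the C8 methylene a ketal-masked ketone.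
3. After ring A: C4 (18-CH2OH α, 19-CH3 β) and the trans ring fusion by reductive hydroxymethylation of the Δ4-3-ketone; C3=O removed; butenyl → alkyne → (13E)-enoate by carboalumination; C8 ketone → methylene.
4. Acid 39: 10 + MeI through the fluoride-released enolate (gem-dimethyl), deoxygenation, cross-metathesis and asymmetric methyl conjugate addition (C3′), then ketal → ketone → methylene → epoxide → tertiary alcohol, and oxidation to the acid.
5. Ring order: ring B is present in 1; ring A is closed in step 5; the cyclohexane of 39 is the ring of 1, so no ring is formed for it.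

Key step: step 5

Remark: compounds 14–26 are named with labdane numbering (β = the face of the C10 methyl; C18 = 4α-CH2O, trans to the C10 methyl; C19 = 4β-CH3).
Remark: compound 1 is taken as a catalogue compound. The sense of induction of the copper catalysts in steps 4 and 17 is assigned once by correlation, and the ligand enantiomer that gives the drawn configuration is used.

**Route**

Step 1
Reactants: 1 1,4-dioxaspiro[4.5]dec-6-en-8-one
Product: 2 7-iodo-1,4-dioxaspiro[4.5]dec-6-en-8-one
Conditions: I2, pyridine, CH2Cl2, 0 °C → rt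
Reagents that add atoms: iodine, II
Why: α-Iodination of the enone (conjugate addition of pyridine, iodination of the enolate, elimination) is regiospecific for the α-carbon and leaves the ketal untouched.

Step 2
Reactants: 2 7-iodo-1,4-dioxaspiro[4.5]dec-6-en-8-one
Product: 3 7-methyl-1,4-dioxaspiro[4.5]dec-6-en-8-one
Conditions: (MeBO)3, Pd(dppf)Cl2 (5 mol %), K2CO3, dioxane/H2O, 90 °C
Reagents that add atoms: trimethylboroxine, CB1OB(C)OB(C)O1
Why: Suzuki–Miyaura coupling of the 2-iodoenone puts the methyl group on the α-carbon, which becomes C10 of 26 and the gem-dimethyl carbon of 39.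

Step 3
Reactants: 4 (1-bromoethenyl)trimethylsilane; 5 N-methoxy-N-methylpropanamide
Product: 7 2-(trimethylsilyl)pent-1-en-3-one, via vinyllithium 6 (not isolated)
Conditions: t-BuLi (2 equiv), Et2O, −78 °C; then 5, −78 → 0 °C; NH4Cl
Reagents that add atoms: none
Why: Bromine–lithium exchange gives the α-silyl vinyllithium, which adds once to the Weinreb amide (chelated tetrahedral adduct) and gives the α-silyl vinyl ketone on work-up (Weinreb ketone synthesis).

Step 4
Reactants: 3 7-methyl-1,4-dioxaspiro[4.5]dec-6-en-8-one; 8 but-3-en-1-ylmagnesium bromide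
Product: 10 {[(6R)-6-(but-3-en-1-yl)-7-methyl-1,4-dioxaspiro[4.5]dec-7-en-8-yl]oxy}trimethylsilane, via magnesium enolate 9 (not isolated)
Conditions: Cu(OTf)2 (3 mol %), chiral imidazolinium salt (carbene ligand precursor, 4 mol %), Et2O, −30 °C, slow addition of 8 (1.2 equiv); then TMSCl (2 equiv), Et3N, DMPU, −30 °C → rt; pentane, cold aqueous NaHCO3
Reagents that add atoms: chlorotrimethylsilane, C[Si](C)(C)Cl
Why: The chiral copper–carbene catalyst adds the butenyl group of 8 to the β-carbon of enone 3 (C9 of the labdane half) on one enantioface (copper-catalysed asymmetric conjugate addition), which sets the only stereocentre of 10, and the magnesium enolate 9 is silylated on oxygen by TMSCl, so that the regiodefined tetrasubstituted enolate is stored in isolable form for both halves.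

Step 5
Reactants: 10 {[(6R)-6-(but-3-en-1-yl)-7-methyl-1,4-dioxaspiro[4.5]dec-7-en-8-yl]oxy}trimethylsilane; 7 2-(trimethylsilyl)pent-1-en-3-one
Product: 14 8,8-ethylenedioxy-15,16,17,18-tetranorlabda-4,13-dien-3-one, via lithium enolate 11 (not isolated), via silylated Michael adduct 12 (not isolated), via 1,5-diketone 13 (not isolated)
Conditions: MeLi (1.0 equiv), THF, 0 °C → rt; then 7 (1.2 equiv), −78 → −20 °C; then NaOMe (0.5 equiv), MeOH, 50 °C; NH4Cl
Reagents that add atoms: none
Why: MeLi cleaves the Si–O bond of 10 and releases the tetrasubstituted lithium enolate 11 regiospecifically (C5–O, C10 as the nucleophilic carbon) and free of copper and magnesium salts; 11 attacks the terminal CH2 of 7 (Michael addition, C1–C10), and the α-silyl group stabilises the adduct anion so that proton transfer and polymerisation of the enone are suppressed. Methoxide then removes the silyl group from 12, and the ethyl-ketone enolate of 13 (C4) adds to the C5 carbonyl and loses water (aldol condensation, C4–C5). This closes ring A by a 6-(enolendo)-exo-trig aldol addition; the other enolate of the side-chain ketone (C2) could only close a four-membered ring. The closest known reaction type is the annulation of lithium enolates, generated regiospecifically from trimethylsilyl enol ethers with MeLi, with α-silyl vinyl ketones (Robinson annulation in its α-silyl vinyl ketone variant). The one new stereocentre, C10, is controlled by C9 (1,2-induction): the enone enters anti to the butenyl group, which sits pseudoaxial to avoid allylic strain with the C10 methyl, so that the methyl ends cis to the side chain. The step needs C- over O-attack, reaction at C10 and not at C6, and no enolate equilibration, which the soft α-silyl enone, the enolate position fixed in 10 and the aprotic low-temperature conditions should secure.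

Step 6
Reactants: 14 8,8-ethylenedioxy-15,16,17,18-tetranorlabda-4,13-dien-3-one
Product: 16 8,8-ethylenedioxy-18-hydroxy-15,16,17-trinorlabd-13-en-3-one, via lithium enolate 15 (not isolated)
Conditions: Li, NH3(l)/THF, t-BuOH (1 equiv), −78 °C; isoprene; NH3 off; then CH2O (gas), THF, −78 → −40 °C; NH4Cl
Reagents that add atoms: formaldehyde, C=O
Why: Dissolving-metal reduction of the enone (Birch-type reductive alkylation) protonates C5 from the α face to give the trans-decalin, and the C3/C4 lithium enolate takes formaldehyde at C4 from the α face, anti to the axial C10 methyl, so that CH2OH becomes 4α (C18) and the methyl 4β, as in known reductive hydroxymethylations of 4-methyl-Δ4-3-ketones; the isolated alkene and the ketal are inert.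

Step 7
Reactants: 16 8,8-ethylenedioxy-18-hydroxy-15,16,17-trinorlabd-13-en-3-one
Product: 17 8,8-ethylenedioxy-18-(methoxymethoxy)-15,16,17-trinorlabd-13-en-3-one
Conditions: MeOCH2Cl, i-Pr2NEt, CH2Cl2, 0 °C → rt
Reagents that add atoms: chloromethyl methyl ether, COCCl
Why: Alkylation of the neopentyl hydroxyl under mild amine base protects the β-hydroxy ketone against retro-aldol loss of formaldehyde in the next, strongly basic step.

Step 8
Reactants: 17 8,8-ethylenedioxy-18-(methoxymethoxy)-15,16,17-trinorlabd-13-en-3-one
Product: 19 8,8-ethylenedioxy-18-(methoxymethoxy)-15,16,17-trinorlabd-13-ene, via hydrazone 18 (not isolated)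
Conditions: N2H4·H2O, diethylene glycol, 130 °C; then KOH, 200 °C (under N2)
Reagents that add atoms: none
Why: Wolff–Kishner reduction (Huang–Minlon variant) removes the hindered C3 carbonyl; the acetals, the ether and the isolated alkene tolerate hydrazine and KOH, and C4 has no hydrogen, so that neither elimination nor epimerisation is possible.

Step 9
Reactants: 19 8,8-ethylenedioxy-18-(methoxymethoxy)-15,16,17-trinorlabd-13-ene
Product: 21 8,8-ethylenedioxy-18-(methoxymethoxy)-14,15,16,17-tetranorlabdan-13-al, via ozonide 20 (not isolated)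
Conditions: O3, CH2Cl2, −78 °C; then PPh3, −78 °C → rt
Reagents that add atoms: ozone, [O-][O+]=O
Why: Ozonolysis of the only alkene with reductive work-up cuts C13=C14 to the C13 aldehyde while the ketal still masks the C8 ketone, so that no intramolecular aldol reaction can follow.

Step 10
Reactants: 21 8,8-ethylenedioxy-18-(methoxymethoxy)-14,15,16,17-tetranorlabdan-13-al
Product: 22 8,8-ethylenedioxy-18-(methoxymethoxy)-15,16,17-trinorlabd-13-yne
Conditions: dimethyl (1-diazo-2-oxopropyl)phosphonate, K2CO3, MeOH, 0 °C → rt
Reagents that add atoms: dimethyl (1-diazo-2-oxopropyl)phosphonate, COP(=O)(OC)C(=[N+]=[N-])C(C)=O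
Why: Seyferth–Gilbert homologation with the Ohira–Bestmann reagent turns the aldehyde into the terminal alkyne C13≡C14 under mild carbonate conditions.

Step 11
Reactants: 22 8,8-ethylenedioxy-18-(methoxymethoxy)-15,16,17-trinorlabd-13-yne
Product: 23 18-hydroxy-15,16,17-trinorlabd-13-yn-8-one
Conditions: 6 M HCl, THF, 50 °C
Reagents that add atoms: water, O
Why: Aqueous acid hydrolyses the dioxolane to the C8 ketone and the methoxymethyl ether to the free C18 alcohol in one operation; C9, now α to the ketone, keeps the equatorial (β) side chain, which is the thermodynamic configuration.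

Step 12
Reactants: 23 18-hydroxy-15,16,17-trinorlabd-13-yn-8-one
Product: 24 15,16-dinorlabd-8(17)-en-13-yn-18-ol
Conditions: Ph3PCH3Br, KOt-Bu (4 equiv each), toluene, 0 → 60 °C
Reagents that add atoms: methyltriphenylphosphonium bromide, [Br-].C[P+](c1ccccc1)(c1ccccc1)c1ccccc1
Why: Wittig methylenation of the hindered C8 ketone with excess ylide (which also deprotonates the hydroxyl reversibly) installs the exocyclic C8=C17 double bond.

Step 13
Reactants: 24 15,16-dinorlabd-8(17)-en-13-yn-18-ol
Product: 26 methyl (13E)-18-hydroxylabda-8(17),13-dien-15-oate, via alkenylalane 25 (not isolated)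
Conditions: Me3Al (4 equiv), Cp2ZrCl2 (0.3 equiv), CH2Cl2, 0 °C → rt; then ClCO2Me, rt; aqueous HCl work-up
Reagents that add atoms: trimethylaluminium, C[Al](C)C; methyl chloroformate, COC(=O)Cl
Why: Zirconium-catalysed methylalumination of the terminal alkyne (Negishi carboalumination) is a syn addition with methyl on C13 and aluminium on C14, and the alkenylalane is acylated by the chloroformate with retention, which should give only the 13E enoate; the 1,1-disubstituted alkene is inert and the hydroxyl is carried as its poorly nucleophilic dimethylaluminium alkoxide.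

Step 14
Reactants: 10 {[(6R)-6-(but-3-en-1-yl)-7-methyl-1,4-dioxaspiro[4.5]dec-7-en-8-yl]oxy}trimethylsilane
Product: 28 (6R)-6-(but-3-en-1-yl)-7,7-dimethyl-1,4-dioxaspiro[4.5]decan-8-one, via ammonium enolate 27 (not isolated)
Conditions: BnMe3N+ F− (anhydrous, 1.1 equiv), MeI (5 equiv), 4 Å molecular sieves, THF, 0 °C → rt
Reagents that add atoms: iodomethane, CI
Why: Fluoride cleaves the Si–O bond of 10 and gives the quaternary ammonium enolate 27 regiospecifically, which is C-methylated by MeI at the carbon that already bears a methyl group (regiospecific alkylation of a silyl enol ether through its ammonium enolate), so that this carbon becomes the gem-dimethyl carbon and the only stereocentre of 28 is the one set in step 4.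

Step 15
Reactants: 28 (6R)-6-(but-3-en-1-yl)-7,7-dimethyl-1,4-dioxaspiro[4.5]decan-8-one
Product: 30 (6R)-6-(but-3-en-1-yl)-7,7-dimethyl-1,4-dioxaspiro[4.5]decane, via hydrazone 29 (not isolated)
Conditions: N2H4·H2O, diethylene glycol, 130 °C; then KOH, 200 °C (under N2)
Reagents that add atoms: none
Why: Wolff–Kishner reduction (Huang–Minlon variant) removes the ketone next to the quaternary carbon; the stereocentre is β to the carbonyl and cannot epimerise.

Step 16
Reactants: 30 (6R)-6-(but-3-en-1-yl)-7,7-dimethyl-1,4-dioxaspiro[4.5]decane; 31 methyl acrylate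
Product: 32 methyl (2E)-5-[(6R)-7,7-dimethyl-1,4-dioxaspiro[4.5]decan-6-yl]pent-2-enoate
Conditions: second-generation Grubbs catalyst (3 mol %), 31 (5 equiv), CH2Cl2, 40 °C
Reagents that add atoms: none
Why: Olefin cross-metathesis of the monosubstituted alkene with the electron-poor acrylate should give the (E)-enoate selectively and adds the last carbon of the acid chain (C1′).

Step 17
Reactants: 32 methyl (2E)-5-[(6R)-7,7-dimethyl-1,4-dioxaspiro[4.5]decan-6-yl]pent-2-enoate
Product: 33 methyl (3S)-5-[(6R)-7,7-dimethyl-1,4-dioxaspiro[4.5]decan-6-yl]-3-methylpentanoate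
Conditions: MeMgBr, CuI (2 mol %), Tol-BINAP (3 mol %, the enantiomer that gives 3S), t-BuOMe, −20 °C; NH4Cl
Reagents that add atoms: methylmagnesium bromide, C[Mg]Br
Why: Copper-catalysed asymmetric conjugate addition of the methyl Grignard reagent to the (E)-enoate sets C3′ under control of the ligand (catalyst control, the ring stereocentre is four bonds away), and the ketal and the ester survive at low temperature.

Step 18
Reactants: 33 methyl (3S)-5-[(6R)-7,7-dimethyl-1,4-dioxaspiro[4.5]decan-6-yl]-3-methylpentanoate
Product: 34 methyl (3S)-5-[(1R)-2,2-dimethyl-6-oxocyclohexyl]-3-methylpentanoate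
Conditions: 1 M HCl, THF, 0 °C → rt (short)
Reagents that add atoms: water, O
Why: Mild acid hydrolysis of the ketal frees the ketone; the conditions are kept cold and short because the ring CH is now α to the carbonyl and is the only stereocentre of the ring.

Step 19
Reactants: 34 methyl (3S)-5-[(1R)-2,2-dimethyl-6-oxocyclohexyl]-3-methylpentanoate
Product: 35 methyl (3S)-5-[(1R)-2,2-dimethyl-6-methylidenecyclohexyl]-3-methylpentanoate
Conditions: Zn, CH2Br2, TiCl4, THF/CH2Cl2, 0 °C → rt
Reagents that add atoms: dibromomethane, BrCBr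
Why: Takai–Lombardo methylenation is not basic, so the α-stereocentre should not epimerise, and the zinc–titanium reagent does not attack the ester.

Step 20
Reactants: 35 methyl (3S)-5-[(1R)-2,2-dimethyl-6-methylidenecyclohexyl]-3-methylpentanoate
Product: 36 methyl (3S)-5-[(3R,4R)-5,5-dimethyl-1-oxaspiro[2.5]octan-4-yl]-3-methylpentanoate
Conditions: mCPBA, NaHCO3, CH2Cl2, 0 °C
Reagents that add atoms: 3-chloroperoxybenzoic acid, OOC(=O)c1cccc(Cl)c1
Why: Epoxidation with the peracid (Prilezhaev reaction) should come from the face of the exocyclic alkene that is not shielded by the axial methyl of the gem-dimethyl carbon (chair with the side chain equatorial), which puts the oxygen equatorial and trans to the side chain, as in the α-face epoxidation of labd-8(17)-enes.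

Step 21
Reactants: 36 methyl (3S)-5-[(3R,4R)-5,5-dimethyl-1-oxaspiro[2.5]octan-4-yl]-3-methylpentanoate
Product: 37 (3S)-5-[(1R,2R)-2-hydroxy-2,6,6-trimethylcyclohexyl]-3-methylpentan-1-ol
Conditions: LiAlH4, THF, 0 °C → reflux; aqueous work-up
Reagents that add atoms: none
Why: LiAlH4 opens the 1,1-disubstituted epoxide at its CH2 carbon (SN2), which leaves the C–O bond at the ring carbon untouched and gives the tertiary alcohol, and it reduces the ester to the primary alcohol in the same operation.

Step 22
Reactants: 37 (3S)-5-[(1R,2R)-2-hydroxy-2,6,6-trimethylcyclohexyl]-3-methylpentan-1-ol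
Product: 39 (3S)-5-[(1R,2R)-2-hydroxy-2,6,6-trimethylcyclohexyl]-3-methylpentanoic acid, via hydroxy aldehyde 38 (not isolated)
Conditions: TEMPO (cat.), NaOCl (cat.), NaClO2, MeCN/phosphate buffer (pH 6.7), 35 °C
Reagents that add atoms: sodium chlorite, [Na+].[O-]Cl=O
Why: TEMPO-catalysed oxidation takes the primary alcohol to the aldehyde and chlorite takes the aldehyde to the acid (Pinnick-type oxidation), while the tertiary alcohol cannot be oxidised.

Step 23
Reactants: 26 methyl (13E)-18-hydroxylabda-8(17),13-dien-15-oate; 39 (3S)-5-[(1R,2R)-2-hydroxy-2,6,6-trimethylcyclohexyl]-3-methylpentanoic acid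
Product: 40 methyl (13E)-18-{[(3S)-5-[(1R,2R)-2-hydroxy-2,6,6-trimethylcyclohexyl]-3-methylpentanoyl]oxy}labda-8(17),13-dien-15-oate (CNP0174687.1)
Conditions: EDC·HCl, DMAP, CH2Cl2, rt
Reagents that add atoms: none
Why: Steglich esterification joins the primary neopentyl C18 alcohol with the acid; the tertiary alcohol of 39 is too hindered to be acylated, and the lactone it could form would be eight-membered.

**Compound list**

1 | 1,4-dioxaspiro[4.5]dec-6-en-8-one | O=C1C=CC2(CC1)OCCO2 | starting material
2 | 7-iodo-1,4-dioxaspiro[4.5]dec-6-en-8-one | O=C1C(I)=CC2(CC1)OCCO2 | intermediate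
3 | 7-methyl-1,4-dioxaspiro[4.5]dec-6-en-8-one | O=C1C(C)=CC2(CC1)OCCO2 | intermediate
4 | (1-bromoethenyl)trimethylsilane | C=C(Br)[Si](C)(C)C | starting material
5 | N-methoxy-N-methylpropanamide | CCC(=O)N(C)OC | starting material
6 | [1-(trimethylsilyl)ethenyl]lithium (not isolated) | [Li]C(=C)[Si](C)(C)C | intermediate
7 | 2-(trimethylsilyl)pent-1-en-3-one | C=C([Si](C)(C)C)C(=O)CC | intermediate
8 | but-3-en-1-ylmagnesium bromide | C=CCC[Mg]Br | starting material
9 | bromomagnesium (6R)-6-(but-3-en-1-yl)-7-methyl-1,4-dioxaspiro[4.5]dec-7-en-8-olate (not isolated) | CC1=C(O[Mg]Br)CCC2(OCCO2)[C@@H]1CCC=C | intermediate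
10 | {[(6R)-6-(but-3-en-1-yl)-7-methyl-1,4-dioxaspiro[4.5]dec-7-en-8-yl]oxy}trimethylsilane | CC1=C(O[Si](C)(C)C)CCC2(OCCO2)[C@@H]1CCC=C | intermediate
11 | lithium (6R)-6-(but-3-en-1-yl)-7-methyl-1,4-dioxaspiro[4.5]dec-7-en-8-olate (not isolated) | CC1=C(O[Li])CCC2(OCCO2)[C@@H]1CCC=C | intermediate
12 | (6R,7R)-6-(but-3-en-1-yl)-7-methyl-7-[3-oxo-2-(trimethylsilyl)pentyl]-1,4-dioxaspiro[4.5]decan-8-one (silyl-bearing carbon as a mixture; not isolated) | CCC(=O)C([Si](C)(C)C)C[C@@]1(C)C(=O)CCC2(OCCO2)[C@@H]1CCC=C | intermediate
13 | (6R,7R)-6-(but-3-en-1-yl)-7-methyl-7-(3-oxopentyl)-1,4-dioxaspiro[4.5]decan-8-one (not isolated) | CCC(=O)CC[C@@]1(C)C(=O)CCC2(OCCO2)[C@@H]1CCC=C | intermediate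
14 | 8,8-ethylenedioxy-15,16,17,18-tetranorlabda-4,13-dien-3-one (9R,10R; 9β-butenyl, 10β-methyl) | O1CCOC12CCC3=C(C)C(=O)CC[C@]3(C)[C@H]2CCC=C | intermediate
15 | lithium enolate (C3–OLi, C3=C4) of 8,8-ethylenedioxy-15,16,17,18-tetranor-5α-labd-13-en-3-one (not isolated) | O1CCOC12CC[C@H]3C(C)=C(O[Li])CC[C@]3(C)[C@H]2CCC=C | intermediate
16 | 8,8-ethylenedioxy-18-hydroxy-15,16,17-trinorlabd-13-en-3-one (5α-H, 4α-CH2OH, 4β-CH3) | O1CCOC12CC[C@H]3[C@](C)(CO)C(=O)CC[C@]3(C)[C@H]2CCC=C | intermediate
17 | 8,8-ethylenedioxy-18-(methoxymethoxy)-15,16,17-trinorlabd-13-en-3-one | O1CCOC12CC[C@H]3[C@](C)(COCOC)C(=O)CC[C@]3(C)[C@H]2CCC=C | intermediate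
18 | hydrazone of 17 at C3 (not isolated) | O1CCOC12CC[C@H]3[C@](C)(COCOC)C(=NN)CC[C@]3(C)[C@H]2CCC=C | intermediate
19 | 8,8-ethylenedioxy-18-(methoxymethoxy)-15,16,17-trinorlabd-13-ene | O1CCOC12CC[C@H]3[C@](C)(COCOC)CCC[C@]3(C)[C@H]2CCC=C | intermediate
20 | 13,14-ozonide (1,2,4-trioxolane) of 19 (not isolated) | O1CCOC12CC[C@H]3[C@](C)(COCOC)CCC[C@]3(C)[C@H]2CCC4OOCO4 | intermediate
21 | 8,8-ethylenedioxy-18-(methoxymethoxy)-14,15,16,17-tetranorlabdan-13-al | O1CCOC12CC[C@H]3[C@](C)(COCOC)CCC[C@]3(C)[C@H]2CCC=O | intermediate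
22 | 8,8-ethylenedioxy-18-(methoxymethoxy)-15,16,17-trinorlabd-13-yne | O1CCOC12CC[C@H]3[C@](C)(COCOC)CCC[C@]3(C)[C@H]2CCC#C | intermediate
23 | 18-hydroxy-15,16,17-trinorlabd-13-yn-8-one | O=C1CC[C@H]2[C@](C)(CO)CCC[C@]2(C)[C@H]1CCC#C | intermediate
24 | 15,16-dinorlabd-8(17)-en-13-yn-18-ol | C=C1CC[C@H]2[C@](C)(CO)CCC[C@]2(C)[C@H]1CCC#C | intermediate
25 | dimethyl[(13E)-18-(dimethylalumanyloxy)-15-norlabda-8(17),13-dien-14-yl]alumane (not isolated) | C=C1CC[C@H]2[C@](C)(CO[Al](C)C)CCC[C@]2(C)[C@H]1CC/C(C)=C/[Al](C)C | intermediate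
26 | methyl (13E)-18-hydroxylabda-8(17),13-dien-15-oate | C=C1CC[C@H]2[C@](C)(CO)CCC[C@]2(C)[C@H]1CC/C(C)=C/C(=O)OC | intermediate
27 | benzyltrimethylammonium (6R)-6-(but-3-en-1-yl)-7-methyl-1,4-dioxaspiro[4.5]dec-7-en-8-olate (not isolated) | C[N+](C)(C)Cc1ccccc1.CC1=C([O-])CCC2(OCCO2)[C@@H]1CCC=C | intermediate
28 | (6R)-6-(but-3-en-1-yl)-7,7-dimethyl-1,4-dioxaspiro[4.5]decan-8-one | C=CCC[C@@H]1C(C)(C)C(=O)CCC12OCCO2 | intermediate
29 | hydrazone of 28 (not isolated) | C=CCC[C@@H]1C(C)(C)C(=NN)CCC12OCCO2 | intermediate
30 | (6R)-6-(but-3-en-1-yl)-7,7-dimethyl-1,4-dioxaspiro[4.5]decane | C=CCC[C@@H]1C(C)(C)CCCC12OCCO2 | intermediate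
31 | methyl acrylate | C=CC(=O)OC | starting material
32 | methyl (2E)-5-[(6R)-7,7-dimethyl-1,4-dioxaspiro[4.5]decan-6-yl]pent-2-enoate | COC(=O)/C=C/CC[C@@H]1C(C)(C)CCCC12OCCO2 | intermediate
33 | methyl (3S)-5-[(6R)-7,7-dimethyl-1,4-dioxaspiro[4.5]decan-6-yl]-3-methylpentanoate | COC(=O)C[C@@H](C)CC[C@@H]1C(C)(C)CCCC12OCCO2 | intermediate
34 | methyl (3S)-5-[(1R)-2,2-dimethyl-6-oxocyclohexyl]-3-methylpentanoate | COC(=O)C[C@@H](C)CC[C@@H]1C(C)(C)CCCC1=O | intermediate
35 | methyl (3S)-5-[(1R)-2,2-dimethyl-6-methylidenecyclohexyl]-3-methylpentanoate | COC(=O)C[C@@H](C)CC[C@@H]1C(C)(C)CCCC1=C | intermediate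
36 | methyl (3S)-5-[(3R,4R)-5,5-dimethyl-1-oxaspiro[2.5]octan-4-yl]-3-methylpentanoate | COC(=O)C[C@@H](C)CC[C@@H]1C(C)(C)CCC[C@]12CO2 | intermediate
37 | (3S)-5-[(1R,2R)-2-hydroxy-2,6,6-trimethylcyclohexyl]-3-methylpentan-1-ol | OCC[C@@H](C)CC[C@@H]1C(C)(C)CCC[C@@]1(C)O | intermediate
38 | (3S)-5-[(1R,2R)-2-hydroxy-2,6,6-trimethylcyclohexyl]-3-methylpentanal (not isolated) | O=CC[C@@H](C)CC[C@@H]1C(C)(C)CCC[C@@]1(C)O | intermediate
39 | (3S)-5-[(1R,2R)-2-hydroxy-2,6,6-trimethylcyclohexyl]-3-methylpentanoic acid | OC(=O)C[C@@H](C)CC[C@@H]1C(C)(C)CCC[C@@]1(C)O | intermediate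
40 | methyl (13E)-18-{[(3S)-5-[(1R,2R)-2-hydroxy-2,6,6-trimethylcyclohexyl]-3-methylpentanoyl]oxy}labda-8(17),13-dien-15-oate (CNP0174687.1) | C=C1CC[C@H]2[C@](C)(COC(=O)C[C@@H](C)CC[C@@H]3C(C)(C)CCC[C@@]3(C)O)CCC[C@]2(C)[C@H]1CC/C(C)=C/C(=O)OC | target

**Step count and risks**

Total step count: 23. Longest linear sequence: 13 steps (1, 2, 4–13, 23; the line 1, 2, 4, 14–22, 23 is equally long).

Steps most likely to fail:

1. Step 5. What may go wrong: slow Michael capture of the hindered tetrasubstituted lithium enolate, so that proton transfer (enolate equilibration) and anionic polymerisation of 7 compete, and erosion of the trans entry at C10 by the neighbouring ketal. Fallback (sets out from 10, comes back at 14): 10 is cleaved with K2CO3 in MeOH (0 °C → rt) to the methyl ketone (6R)-6-(but-3-en-1-yl)-7-methyl-1,4-dioxaspiro[4.5]decan-8-one F1, whose C7 epimers converge in the next operation. A classical base-mediated Robinson annulation of F1 with pent-1-en-3-one (NaOMe, MeOH, 0 → 60 °C; thermodynamic enolate at the methyl-bearing carbon, Michael addition anti to the butenyl group, aldol condensation in the same flask) returns 14.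

2. Step 6. What may go wrong: O-hydroxymethylation or polymerisation of formaldehyde instead of C–C bond formation, premature protonation of the enolate (no C18 carbon introduced), over-reduction of the ketone, or retro-aldol loss of formaldehyde during work-up. Fallback (sets out from 14, comes back at 16): the enolate is generated as in step 6 but silylated (TMSCl, Et3N, −78 °C) to the isolable trimethylsilyl enol ether of the 5α-3-ketone F2. F2 is then hydroxymethylated with aqueous formaldehyde and Yb(OTf)3 (cat.) in THF (Mukaiyama-type aldol reaction in water), again from the α face, to give 16.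

3. Step 20. What may go wrong: poor or reversed facial selectivity of the epoxidation, because the monocycle is flexible and the conformer with an axial side chain exposes the other face. Fallback (sets out from 34, comes back at 36 and skips step 19): dimethylsulfonium methylide (Me3S+ I−, KHMDS, THF, −20 °C; Corey–Chaykovsky epoxidation) delivers CH2 to the ketone from the face that the peracid would use on 35, so that the oxygen ends on the opposite face. It is therefore stereocomplementary to step 20 and is the choice if the peracid favours the wrong face; no compound outside the list is made (F0).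

Further compounds
F1 | step 5 | (6R)-6-(but-3-en-1-yl)-7-methyl-1,4-dioxaspiro[4.5]decan-8-one (C7 epimers) | C=CCC[C@@H]1C(C)C(=O)CCC12OCCO2
F2 | step 6 | trimethylsilyl enol ether (C3–OSiMe3, C3=C4) of 8,8-ethylenedioxy-15,16,17,18-tetranor-5α-labd-13-en-3-one | O1CCOC12CC[C@H]3C(C)=C(O[Si](C)(C)C)CC[C@]3(C)[C@H]2CCC=C
F0 | step 20 | none | none
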